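The leftover comes first: at 50.0 min target and other capture product leave 25.3% of the charge unaccounted for in the south run and 26.2% in the north-east run. So your hunch that the substrate charge does not move the outcome looks sound for the flask you want a quick number on.

| flask | substrate | first nucleophile | second nucleophile | remark | time |
|---|---|---|---|---|---|
| south | 20 mM | 60 mM | 90 mM | run made earlier |  |
| north-east | 45 mM | 60 mM | 90 mM | run made earlier |  |
| flask | 30 mM | 60.0 mM | 90.0 mM |  | 50 min |

| run | time / min | target / % | other capture product / % |
|---|---|---|---|
| south | 4.00 | 1.4 | 6.3 |
| south | 6.00 | 4.4 | 9.2 |
| south | 10.0 | 5.6 | 17.0 |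
| south | 15.0 | 9.1 | 24.1 |
| south | 20.0 | 11.3 | 32.2 |
| south | 30.0 | 14.2 | 41.7 |
| south | 50.0 | 19.7 | 55.0 |
| north-east | 2.50 | 3.0 | 5.3 |
| north-east | 8.00 | 4.7 | 13.9 |
| north-east | 15.0 | 6.5 | 23.8 |
| north-east | 20.0 | 9.7 | 31.2 |
| north-east | 30.0 | 15.1 | 40.7 |
| north-east | 40.0 | 17.6 | 48.7 |
| north-east | 50.0 | 18.9 | 54.9 |

(scatter of a reading: 1 percentage point)

- share of target in target plus other capture product at 1.0 min
- share of target in target plus other capture product at 50 min
- which of target and other capture product there is more of at 50 min

- a reading or a percentage of target counts all its forms, free or not

1. I assume each nucleophile captures in proportion to its concentration, an assumption these runs do not probe by their charges, since both have the same nucleophile charges. My first answer for the capture preference, the selectivity factor, is pooled other capture product over target at 50.0 min, times first over second nucleophile charged: 1.90.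

2. Now I put that back in. If each product took one nucleophile, the runs held on average about 56.9 mM of first and 81.1 mM of second nucleophile. With these means the capture preference, other over target per unit of second over first nucleophile, is 2.00.

3. For the flask, the charges give a share of 25.0% at 1.0 min. The same reckoning with the flask's mean nucleophiles gives 25.9% at 50 min, so other capture product stays ahead.

4. The forecast says 26% (21% to 32%) early and 26% (24.3% to 27.7%) late, with other capture product ahead, and finds “no real drift, lag, or dependence on concentration”. My reckoning differs in carrying a small drift of 0.90 percentage points.

The flask gives 25.9% at 1.0 min and 26.3% at 50 min, with 19.5% target, idle adduct counted in, against 54.6% other capture product.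

    substrate → intermediate (k = 0.0280 /min)
    first nucleophile + intermediate → target (k = 11.0 /M/min)
    second nucleophile + intermediate → other capture product (k = 21.0 /M/min)
    intermediate → solvolysis product (k = 0.0270 /min)
    first nucleophile + target ⇌ idle adduct, settled at all times (K = 17.0 /M)

In the flask, the second nucleophile uses the intermediate 2.9 times as fast as the first just after the start, where the capture preference gives 3.00 from the charges, and 2.8 times as fast at 16.9 min. In the neighbour flask with 22 mM of second nucleophile, the preference gives a share of 57.7% from the charges, and that flask gives 58.8% at 1.0 min, with target ahead at 50.0 min, 43.5% against 28.8%.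

The earlier runs and the new flask come from a simulation on assumed constants; scatter was added.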